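## Retrosynthetic overview

- The target comes from tris-angelate diene 28 by a late, reagent-controlled Shi epoxidation of the C10=C11 alkene; the oxirane is the last ring formed.
- The three angelates are placed one at a time from the Yamaguchi mixed anhydride of angelic acid: O5 through a tin acetal on the ring tetraol, then O3 and O8 under a transient O4/O6 phenylboronate. Between them, the C7–C8 bond and the C8 carbinol come from an asymmetric Ni/Cr coupling of a C7 vinyl iodide (from a vinylsilane) with 4-methylpent-3-enal.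
- The ring oxygens come from a hydroxyl-directed cis-dihydroxylation (C5, C6) and a hydroxyl-directed ketone reduction (C3) of a 2-hydroxy-2-methylcyclohex-3-enone.
- Key step: α-ketol ring expansion of a 1-acetylcyclopent-2-en-1-ol, a 1,2-shift of the ring alkenyl carbon that turns the five-membered ring into the six-membered ring and creates C4.
- The cyclopentenol comes from 1-ethoxyvinyllithium and (S)-4-[1-(trimethylsilyl)vinyl]cyclopentenone, itself made by addition–elimination on (S)-4-silyloxycyclopentenone.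

Assumption: (S)-4-hydroxycyclopent-2-en-1-one is bought as the single enantiomer. Atom numbers are those of the target: ring C1 (side chain), C2 (CH2), C3 (OAng), C4 (Me, OH), C5 (OAng), C6 (OH); side chain C7 (=CH2), C8 (OAng), C9, C10/C11 (oxirane).

## Route

Step 1
Reactants: 1 (4S)-4-hydroxycyclopent-2-en-1-one
Product: 2 (4S)-4-[(tert-butyldimethylsilyl)oxy]cyclopent-2-en-1-one
Conditions: TBSCl, imidazole, DMF, 0 °C to rt
Reagents that add atoms: tert-butyldimethylsilyl chloride, CC(C)(C)[Si](C)(C)Cl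
Why: Standard silyl protection of the secondary alcohol (Corey silylation); the stereocentre is untouched and the silyloxy group later serves as the leaving group.

Step 2
Reactants: 2 (4S)-4-[(tert-butyldimethylsilyl)oxy]cyclopent-2-en-1-one; 3 (1-bromoethenyl)trimethylsilane
Product: 6 (4S)-4-[1-(trimethylsilyl)ethenyl]cyclopent-2-en-1-one, via Grignard reagent 4 (not isolated), via trans adduct 5 (not isolated)
Conditions: 3, Mg, THF, 40 °C; then CuBr·SMe2 (10 mol%), 2, THF, –78 °C; aq NH4Cl; crude product, DBU, CH2Cl2, 0 °C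
Reagents that add atoms: none
Why: Copper-catalysed conjugate addition of the vinyl Grignard reagent anti to the silyloxy group, then E1cB loss of silanol (addition–elimination), relays the C–O stereocentre into C1.

Step 3
Reactants: 6 (4S)-4-[1-(trimethylsilyl)ethenyl]cyclopent-2-en-1-one; 7 ethyl vinyl ether
Product: 10 1-{(1R,4S)-1-hydroxy-4-[1-(trimethylsilyl)ethenyl]cyclopent-2-en-1-yl}ethan-1-one, via 1-ethoxyvinyllithium 8 (not isolated), via enol ether carbinol 9 (not isolated)
Conditions: 7, tBuLi, THF, –78 to 0 °C; then 6, –78 °C; then 0.5 M HCl, THF/H2O, 0 °C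
Reagents that add atoms: water, O
Why: 1,2-Addition of the acyl-anion equivalent occurs anti to the C1 substituent, so the new tertiary OH is cis to it; aqueous acid then hydrolyses the enol ether to the methyl ketone.

Step 4
Reactants: 10 1-{(1R,4S)-1-hydroxy-4-[1-(trimethylsilyl)ethenyl]cyclopent-2-en-1-yl}ethan-1-one
Product: 11 (2S,5S)-2-hydroxy-2-methyl-5-[1-(trimethylsilyl)ethenyl]cyclohex-3-en-1-one
Conditions: Cu(OTf)2 (10 mol%), tBu-box (12 mol%; the antipode that matches the substrate and delivers 11, fixed by first running each as a control), 4 Å MS, CH2Cl2, 0 °C to rt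
Reagents that add atoms: none
Why: Proposed new method: a chelate-controlled, alkenyl-selective α-ketol (acyloin) ring expansion. Divalent copper/box binds the hydroxyl and acetyl oxygens in a five-membered chelate (O=C–C–O syn-periplanar), which places the ring alkenyl carbon and the ring CH2 on opposite faces of the acetyl carbonyl; the tert-butyl groups of the matched ligand leave open only the face on which the alkenyl carbon C5 lies. That carbon, which also has the higher migratory aptitude through π-participation, shifts 1,2 from C3 to the acetyl carbon; this expands cyclopentene to cyclohexene and, because the shift is suprafacial within the syn chelate, creates C4 with its OH on the face of the former carbinol OH (cis to the C1 group). The mild, non-equilibrating conditions should stop short of the conjugated isomer that alkyl migration would give. Closest known reaction type: Lewis-acid-catalysed (including enantioselective) α-ketol ring expansion of 1-acylcycloalkanols, not yet shown for 1-acylcycloalk-2-en-1-ols where alkenyl and alkyl migration compete.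

Step 5
Reactants: 11 (2S,5S)-2-hydroxy-2-methyl-5-[1-(trimethylsilyl)ethenyl]cyclohex-3-en-1-one
Product: 13 (2S,3S,4S,5S)-2,3,4-trihydroxy-2-methyl-5-[1-(trimethylsilyl)ethenyl]cyclohexan-1-one, via osmate ester 12 (not isolated)
Conditions: OsO4 (1.05 equiv), TMEDA (1.1 equiv), CH2Cl2, –78 °C; then aq Na2SO3, THF, rt
Reagents that add atoms: osmium tetroxide, O=[Os](=O)(=O)=O
Why: Donohoe hydrogen-bond-directed dihydroxylation: the pseudoaxial tertiary C4–OH delivers the OsO4·TMEDA complex to its own face, giving the all-cis C4/C5/C6 triol, while the hindered silyl-substituted exocyclic alkene is spared.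

Step 6
Reactants: 13 (2S,3S,4S,5S)-2,3,4-trihydroxy-2-methyl-5-[1-(trimethylsilyl)ethenyl]cyclohexan-1-one
Product: 14 (1S,2R,3S,4S,5S)-2-methyl-5-[1-(trimethylsilyl)ethenyl]cyclohexane-1,2,3,4-tetrol
Conditions: Me4NBH(OAc)3, MeCN/AcOH (1:1), –30 to 0 °C
Reagents that add atoms: none
Why: Saksena–Evans hydroxyl-directed reduction: hydride is delivered intramolecularly from acetoxyborohydrides bound to the C4 (α) and C5 (β) hydroxyls, both on the upper face, so the C3–OH ends trans to the C4–OH.

Step 7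
Reactants: 14 (1S,2R,3S,4S,5S)-2-methyl-5-[1-(trimethylsilyl)ethenyl]cyclohexane-1,2,3,4-tetrol
Product: 15 (1S,2R,3S,4S,5S)-5-(1-iodoethenyl)-2-methylcyclohexane-1,2,3,4-tetrol
Conditions: NIS, (CF3)2CHOH, 0 °C
Reagents that add atoms: N-iodosuccinimide, O=C1CCC(=O)N1I
Why: ipso-Iododesilylation of the vinylsilane (electrophilic substitution through the β-silyl cation) gives the 2-iodoalkene before any angelate is present; no stereocentre is involved and free hydroxyls are tolerated.

Step 8
Reactants: 16 angelic acid [(2Z)-2-methylbut-2-enoic acid]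
Product: 17 (2Z)-2-methylbut-2-enoic 2,4,6-trichlorobenzoic anhydride
Conditions: 2,4,6-Cl3C6H2COCl (1.0 equiv), Et3N (1.05 equiv), toluene, rt, 2 h; filtered under argon; the dry toluene solution is used in steps 9, 10 and 13
Reagents that add atoms: 2,4,6-trichlorobenzoyl chloride, O=C(Cl)c1c(Cl)cc(Cl)cc1Cl
Why: Yamaguchi mixed-anhydride formation without DMAP keeps the Z geometry of the angeloyl group, and the two ortho chlorines later steer every nucleophile to the angeloyl carbonyl.

Step 9
Reactants: 15 (1S,2R,3S,4S,5S)-5-(1-iodoethenyl)-2-methylcyclohexane-1,2,3,4-tetrol; 17 (2Z)-2-methylbut-2-enoic 2,4,6-trichlorobenzoic anhydride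
Product: 19 O5-[(2Z)-2-methylbut-2-enoate] of 15 (O3/O4/O6 free), via stannylene acetal 18 (not isolated)
Conditions: Bu2SnO (1.05 equiv), MeOH, reflux, then evaporate; 17 (1.1 equiv), toluene/THF, 0 °C to rt
Reagents that add atoms: none
Why: Stannylene-acetal-directed regioselective acylation: tin bridges a cis-vicinal pair that contains O5 (O5/O6 or O4/O5) and in either acetal activates the equatorial oxygen O5, which alone takes the angeloyl group at room temperature while the unactivated axial O3 does not react; no stereocentre changes.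

Step 10
Reactants: 19 O5-[(2Z)-2-methylbut-2-enoate] of 15 (O3/O4/O6 free); 17 (2Z)-2-methylbut-2-enoic 2,4,6-trichlorobenzoic anhydride
Product: 22 (1S,2R,3S,4S,5S)-2,4-dihydroxy-5-(1-iodoethenyl)-2-methylcyclohexane-1,3-diyl bis[(2Z)-2-methylbut-2-enoate], via phenylboronate 20 (not isolated), via boronate diester 21 (not isolated)
Conditions: PhB(OH)2 (1.05 equiv), toluene, 4 Å MS, 50 °C; then 17 (2.5 equiv), Et3N, 80 °C, dark; then pinacol, rt
Reagents that add atoms: none
Why: Phenylboronic acid bridges the cis 1,3-diaxial O4/O6 pair (as in ribopyranoside 2,4-boronates), so the Yamaguchi-type esterification (no DMAP, hence no Z-to-E isomerisation) can reach only the axial O3; pinacol exchange then frees the diol.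

Step 11
Reactants: 23 4-methylpent-3-en-1-ol
Product: 24 4-methylpent-3-enal
Conditions: Dess–Martin periodinane, NaHCO3, CH2Cl2, 0 °C; solution used at once
Reagents that add atoms: none
Why: Buffered Dess–Martin oxidation gives the β,γ-unsaturated aldehyde without isomerisation into conjugation.

Step 12
Reactants: 22 (1S,2R,3S,4S,5S)-2,4-dihydroxy-5-(1-iodoethenyl)-2-methylcyclohexane-1,3-diyl bis[(2Z)-2-methylbut-2-enoate]; 24 4-methylpent-3-enal
Product: 25 (1S,2R,3S,4S,5R)-2,4-dihydroxy-5-[(3S)-3-hydroxy-6-methylhepta-1,5-dien-2-yl]-2-methylcyclohexane-1,3-diyl bis[(2Z)-2-methylbut-2-enoate]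
Conditions: CrCl2 (4 equiv), Kishi oxazoline–sulfonamide ligand N-[2-(4-tert-butyl-4,5-dihydrooxazol-2-yl)-6-methylphenyl]methanesulfonamide (4.4 equiv, antipode chosen for 8S), Et3N (4.4 equiv), NiCl2 (5 mol%), THF, rt
Reagents that add atoms: none
Why: Nozaki–Hiyama–Kishi coupling forms C7–C8 in the presence of the two esters and the free O4/O6 hydroxyls; the C8 carbinol is set by the chiral sulfonamide–chromium complex (reagent control).

Step 13
Reactants: 25 (1S,2R,3S,4S,5R)-2,4-dihydroxy-5-[(3S)-3-hydroxy-6-methylhepta-1,5-dien-2-yl]-2-methylcyclohexane-1,3-diyl bis[(2Z)-2-methylbut-2-enoate]; 17 (2Z)-2-methylbut-2-enoic 2,4,6-trichlorobenzoic anhydride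
Product: 28 (1S,2R,3S,4S,5R)-2,4-dihydroxy-2-methyl-5-{(3S)-6-methyl-3-[(2Z)-2-methylbut-2-enoyloxy]hepta-1,5-dien-2-yl}cyclohexane-1,3-diyl bis[(2Z)-2-methylbut-2-enoate], via phenylboronate 26 (not isolated), via boronate triester 27 (not isolated)
Conditions: PhB(OH)2 (1.05 equiv), toluene, 4 Å MS, 50 °C; then 17 (2 equiv), Et3N, 80 °C; then pinacol, rt
Reagents that add atoms: none
Why: With O4/O6 again tied up as the cyclic phenylboronate, the allylic O8 is the only free hydroxyl and is esterified by the DMAP-free Yamaguchi protocol with retention at C8 and without angelate-to-tiglate isomerisation; pinacol exchange then frees the diol.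

Step 14
Reactants: 28 (1S,2R,3S,4S,5R)-2,4-dihydroxy-2-methyl-5-{(3S)-6-methyl-3-[(2Z)-2-methylbut-2-enoyloxy]hepta-1,5-dien-2-yl}cyclohexane-1,3-diyl bis[(2Z)-2-methylbut-2-enoate]
Product: 29 (1S,2R,3S,4S,5R)-5-{(3S)-4-[(2S)-3,3-dimethyloxiran-2-yl]-3-[(2Z)-2-methylbut-2-enoyloxy]but-1-en-2-yl}-2,4-dihydroxy-2-methylcyclohexane-1,3-diyl bis[(2Z)-2-methylbut-2-enoate] (CNP0421750.2)
Conditions: L-fructose-derived Shi ketone (ent-Shi ketone, 1 equiv), KHSO5 (as 2KHSO5·KHSO4·K2SO4), NaHCO3, Bu4NHSO4 (cat.), MeCN/aq Na2EDTA, 0 °C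
Reagents that add atoms: potassium peroxymonosulfate, [K+].[O-]S(=O)(=O)OO
Why: Shi asymmetric epoxidation (chiral dioxirane) attacks only the electron-rich trisubstituted C10=C11 alkene and sets 10S by reagent control with the L-fructose-derived ketone; the near-neutral pH avoids acyl migration to O6 or O4.

## Compound list

1 | (4S)-4-hydroxycyclopent-2-en-1-one | O=C1C=C[C@@H](O)C1 | starting material
2 | (4S)-4-[(tert-butyldimethylsilyl)oxy]cyclopent-2-en-1-one | O=C1C=C[C@@H](O[Si](C)(C)C(C)(C)C)C1 | intermediate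
3 | (1-bromoethenyl)trimethylsilane | C=C(Br)[Si](C)(C)C | starting material
4 | bromo[1-(trimethylsilyl)ethenyl]magnesium | C=C([Mg]Br)[Si](C)(C)C | intermediate
5 | (3S,4S)-4-[(tert-butyldimethylsilyl)oxy]-3-[1-(trimethylsilyl)ethenyl]cyclopentan-1-one (trans) | O=C1C[C@H](C(=C)[Si](C)(C)C)[C@@H](O[Si](C)(C)C(C)(C)C)C1 | intermediate
6 | (4S)-4-[1-(trimethylsilyl)ethenyl]cyclopent-2-en-1-one | O=C1C=C[C@@H](C(=C)[Si](C)(C)C)C1 | intermediate
7 | ethyl vinyl ether (ethoxyethene) | C=COCC | starting material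
8 | (1-ethoxyethenyl)lithium | [Li]C(=C)OCC | intermediate
9 | (1R,4S)-1-(1-ethoxyethenyl)-4-[1-(trimethylsilyl)ethenyl]cyclopent-2-en-1-ol | C=C(OCC)[C@]1(O)C=C[C@@H](C(=C)[Si](C)(C)C)C1 | intermediate
10 | 1-{(1R,4S)-1-hydroxy-4-[1-(trimethylsilyl)ethenyl]cyclopent-2-en-1-yl}ethan-1-one | CC(=O)[C@]1(O)C=C[C@@H](C(=C)[Si](C)(C)C)C1 | intermediate
11 | (2S,5S)-2-hydroxy-2-methyl-5-[1-(trimethylsilyl)ethenyl]cyclohex-3-en-1-one | C=C([Si](C)(C)C)[C@H]1CC(=O)[C@@](C)(O)C=C1 | intermediate
12 | cyclic osmate ester of 13 across O3/O4 of the cyclohexanone (target O5/O6), hexavalent dioxo-osmium chelated by TMEDA | C=C([Si](C)(C)C)[C@H]1CC(=O)[C@@](C)(O)[C@H]2O[Os-2]3(=O)(=O)(O[C@@H]12)[N+](C)(C)CC[N+]3(C)C | intermediate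
13 | (2S,3S,4S,5S)-2,3,4-trihydroxy-2-methyl-5-[1-(trimethylsilyl)ethenyl]cyclohexan-1-one | C=C([Si](C)(C)C)[C@H]1CC(=O)[C@@](C)(O)[C@@H](O)[C@H]1O | intermediate
14 | (1S,2R,3S,4S,5S)-2-methyl-5-[1-(trimethylsilyl)ethenyl]cyclohexane-1,2,3,4-tetrol | C=C([Si](C)(C)C)[C@H]1C[C@H](O)[C@@](C)(O)[C@@H](O)[C@H]1O | intermediate
15 | (1S,2R,3S,4S,5S)-5-(1-iodoethenyl)-2-methylcyclohexane-1,2,3,4-tetrol | C=C(I)[C@H]1C[C@H](O)[C@@](C)(O)[C@@H](O)[C@H]1O | intermediate
16 | angelic acid, (2Z)-2-methylbut-2-enoic acid | C/C=C(/C)C(=O)O | starting material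
17 | (2Z)-2-methylbut-2-enoic 2,4,6-trichlorobenzoic anhydride | C/C=C(/C)C(=O)OC(=O)c1c(Cl)cc(Cl)cc1Cl | intermediate
18 | dibutylstannylene acetal of 15 (target O5 and O6 joined through SnBu2; O3, O4 free) | C=C(I)[C@H]1C[C@H](O)[C@@](C)(O)[C@H]2O[Sn](CCCC)(CCCC)O[C@@H]12 | intermediate
19 | O5-[(2Z)-2-methylbut-2-enoate] of 15 (target numbering; O3, O4, O6 free; ring stereocentres as in 15) | C=C(I)[C@H]1C[C@H](O)[C@@](C)(O)[C@@H](OC(=O)/C(C)=C\C)[C@H]1O | intermediate
20 | cyclic phenylboronate of 19 (target O4 and O6 joined through B–Ph; O3 free, O5 angelate) | C=C(I)[C@H]1C[C@H](O)[C@@]2(C)OB(c3ccccc3)O[C@@H]1[C@@H]2OC(=O)/C(C)=C\C | intermediate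
21 | O3,O5-bis[(2Z)-2-methylbut-2-enoate] of the O4,O6-phenylboronate of 15 | C=C(I)[C@H]1C[C@H](OC(=O)/C(C)=C\C)[C@@]2(C)OB(c3ccccc3)O[C@@H]1[C@@H]2OC(=O)/C(C)=C\C | intermediate
22 | (1S,2R,3S,4S,5S)-2,4-dihydroxy-5-(1-iodoethenyl)-2-methylcyclohexane-1,3-diyl bis[(2Z)-2-methylbut-2-enoate] | C=C(I)[C@H]1C[C@H](OC(=O)/C(C)=C\C)[C@@](C)(O)[C@@H](OC(=O)/C(C)=C\C)[C@H]1O | intermediate
23 | 4-methylpent-3-en-1-ol | CC(C)=CCCO | starting material
24 | 4-methylpent-3-enal | CC(C)=CCC=O | intermediate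
25 | (1S,2R,3S,4S,5R)-2,4-dihydroxy-5-[(3S)-3-hydroxy-6-methylhepta-1,5-dien-2-yl]-2-methylcyclohexane-1,3-diyl bis[(2Z)-2-methylbut-2-enoate] | C=C([C@H](CC=C(C)C)O)[C@H]1C[C@H](OC(=O)/C(C)=C\C)[C@@](C)(O)[C@@H](OC(=O)/C(C)=C\C)[C@H]1O | intermediate
26 | cyclic phenylboronate of 25 (target O4 and O6 joined through B–Ph; O8 free) | C=C([C@H](CC=C(C)C)O)[C@H]1C[C@H](OC(=O)/C(C)=C\C)[C@@]2(C)OB(c3ccccc3)O[C@@H]1[C@@H]2OC(=O)/C(C)=C\C | intermediate
27 | O8-[(2Z)-2-methylbut-2-enoate] of phenylboronate 26 (O3, O5, O8 all angelates) | C=C([C@H](CC=C(C)C)OC(=O)/C(C)=C\C)[C@H]1C[C@H](OC(=O)/C(C)=C\C)[C@@]2(C)OB(c3ccccc3)O[C@@H]1[C@@H]2OC(=O)/C(C)=C\C | intermediate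
28 | (1S,2R,3S,4S,5R)-2,4-dihydroxy-2-methyl-5-{(3S)-6-methyl-3-[(2Z)-2-methylbut-2-enoyloxy]hepta-1,5-dien-2-yl}cyclohexane-1,3-diyl bis[(2Z)-2-methylbut-2-enoate] | C=C([C@H](CC=C(C)C)OC(=O)/C(C)=C\C)[C@H]1C[C@H](OC(=O)/C(C)=C\C)[C@@](C)(O)[C@@H](OC(=O)/C(C)=C\C)[C@H]1O | intermediate
29 | (1S,2R,3S,4S,5R)-5-{(3S)-4-[(2S)-3,3-dimethyloxiran-2-yl]-3-[(2Z)-2-methylbut-2-enoyloxy]but-1-en-2-yl}-2,4-dihydroxy-2-methylcyclohexane-1,3-diyl bis[(2Z)-2-methylbut-2-enoate] | C=C([C@H](C[C@@H]1OC1(C)C)OC(=O)/C(C)=C\C)[C@H]1C[C@H](OC(=O)/C(C)=C\C)[C@@](C)(O)[C@@H](OC(=O)/C(C)=C\C)[C@H]1O | target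

## Step count and risks

Total step count: 14. Longest linear sequence: 12 (steps 1–7, 9, 10, 12, 13 and 14, from 1); steps 8 and 11 are one-step side branches.

Steps most likely to fail:

**Step 4 (new α-ketol ring expansion).** The risk is alkyl instead of alkenyl migration (giving the conjugated 6-hydroxy-6-methylcyclohex-2-enone) or loss of the stereochemical relay to C4. The fallback uses known chemistry, sets out from 6 and comes back at 11. 1-Lithio-1-(methylselanyl)ethane (from 1,1-bis(methylselanyl)ethane and nBuLi, THF, –78 °C) adds 1,2 and anti to the C1 group to give the β-hydroxy selenide (1R,4S)-1-[1-(methylselanyl)ethyl]-4-[1-(trimethylsilyl)ethenyl]cyclopent-2-en-1-ol F1. AgBF4 on Al2O3 in CH2Cl2 then triggers the Krief semipinacol ring enlargement with migration of the alkenyl carbon to give (5S)-2-methyl-5-[1-(trimethylsilyl)ethenyl]cyclohex-3-en-1-one F2. Deprotonation at C4 with KHMDS (THF, –78 °C) and Davis hydroxylation of the dienolate with (camphorsulfonyl)oxaziridine (antipode chosen to deliver oxygen cis to the C1 group) gives 11.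

**Step 9 (tin-directed mono-angeloylation at O5 of a tetraol).** The risks are acylation at O6 or O3 instead of O5, or over-acylation. The fallback sets out from 15 and comes back at 21; it gives up the tin-directed choice between hydroxyls and instead masks the two that must stay free. PhB(OH)2 (toluene, 4 Å MS, 50 °C) converts 15 into the cyclic O4,O6-phenylboronate of 15 F3, in which O3 and O5 are the only free hydroxyls. An excess of 17 (Et3N, toluene, 80 °C, dark) then esterifies both to give 21, from which pinacol releases 22 as in step 10. The price is that two hindered positions must be driven to completion in one operation, without an isolated mono-ester to prove the position of each acyl group.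

**Step 12 (C8 configuration in the Ni/Cr coupling).** The coupling itself is robust; the risk is a low diastereomer ratio at C8. The fallback sets out from 22 and 24 and comes back at 25. Ligand-free coupling (CrCl2, NiCl2 cat., DMSO) gives 25 together with its C8 epimer (1S,2R,3S,4S,5R)-2,4-dihydroxy-5-[(3R)-3-hydroxy-6-methylhepta-1,5-dien-2-yl]-2-methylcyclohexane-1,3-diyl bis[(2Z)-2-methylbut-2-enoate] F4. MnO2 (CH2Cl2, rt) oxidises only the allylic C8 alcohol of the mixture to the enone (1S,2R,3S,4S,5R)-2,4-dihydroxy-2-methyl-5-(6-methyl-3-oxohepta-1,5-dien-2-yl)cyclohexane-1,3-diyl bis[(2Z)-2-methylbut-2-enoate] F5. Corey–Bakshi–Shibata reduction with (R)-Me-CBS and catecholborane (toluene, –78 °C; the α-substituted vinyl group acts as the large group) then returns 25 as the 8S alcohol.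

Further compounds

F1 | step 4 | (1R,4S)-1-[(1RS)-1-(methylselanyl)ethyl]-4-[1-(trimethylsilyl)ethenyl]cyclopent-2-en-1-ol | C[Se]C(C)[C@]1(O)C=C[C@@H](C(=C)[Si](C)(C)C)C1
F2 | step 4 | (2RS,5S)-2-methyl-5-[1-(trimethylsilyl)ethenyl]cyclohex-3-en-1-one | C=C([Si](C)(C)C)[C@H]1CC(=O)C(C)C=C1
F3 | step 9 | cyclic O4,O6-phenylboronate of 15 (target O4 and O6 joined through B–Ph; O3, O5 free) | C=C(I)[C@H]1C[C@H](O)[C@@]2(C)OB(c3ccccc3)O[C@@H]1[C@@H]2O
F4 | step 12 | (1S,2R,3S,4S,5R)-2,4-dihydroxy-5-[(3R)-3-hydroxy-6-methylhepta-1,5-dien-2-yl]-2-methylcyclohexane-1,3-diyl bis[(2Z)-2-methylbut-2-enoate] | C=C([C@@H](CC=C(C)C)O)[C@H]1C[C@H](OC(=O)/C(C)=C\C)[C@@](C)(O)[C@@H](OC(=O)/C(C)=C\C)[C@H]1O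
F5 | step 12 | (1S,2R,3S,4S,5R)-2,4-dihydroxy-2-methyl-5-(6-methyl-3-oxohepta-1,5-dien-2-yl)cyclohexane-1,3-diyl bis[(2Z)-2-methylbut-2-enoate] | C=C(C(=O)CC=C(C)C)[C@H]1C[C@H](OC(=O)/C(C)=C\C)[C@@](C)(O)[C@@H](OC(=O)/C(C)=C\C)[C@H]1O
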